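Peniophorin (benzofuran numbering) is opened at the lactone O1–C2 bond and then at C7a–C3a of the six-membered ring. The key step exploits two features: the run C5–C6–C7–C7a, oxygenated at C5, C6 and C7a, is a cleaved squarate ring, and the triad C4–C3a–C3 with its two identical 4-hydroxyphenyl groups is a 1,3-diarylallene. Heating a squarate-derived 4-allenyl-4-hydroxycyclobutenone, whose allene terminus already carries the C2 ester, opens the four-membered ring to a vinylketene and closes the hexasubstituted carbocycle onto the central allene carbon in one operation, at the oxidation level of the target. Acid lactonisation and demethylation then finish the pigment.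

Key step: step 5

Remark on the chemistry: lithiated 7 is drawn as bonding through its sp terminus to give allenyl carbinol 9; bonding through the benzylic terminus, or use of 7 partly isomerised to its allene, would lead after the second deprotonation to the same delocalised anion, so the route does not depend on that ratio.

Step 1
Reactants: 1 diisopropyl squarate; 2 phenyllithium
Product: 4 3-isopropoxy-4-phenylcyclobut-3-ene-1,2-dione, via squarate carbinol 3 (not isolated)
Conditions: PhLi (1.05 equiv), THF, −78 °C; cold 1 M HCl quench; crude 3 in CH2Cl2, 12 M HCl (cat.), rt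
Reagents that add atoms: none
Why: Phenyllithium adds 1,2 to one squarate carbonyl and, under acid, the tertiary carbinol ionises with help from the neighbouring enol ether, water returns at the alkoxy-bearing carbon and isopropanol is expelled, which restores the dione with phenyl in place of one alkoxy group (organolithium 1,2-addition to a squarate ester, then acid-promoted 1,3-transposition); the racemic carbinol centre of 3 is destroyed.

Step 2
Reactants: 5 4-ethynylanisole; 6 4-methoxybenzyl chloride
Product: 7 1,3-bis(4-methoxyphenyl)prop-1-yne
Conditions: PdCl2(MeCN)2 (2 mol %), XPhos (6 mol %), Cs2CO3, THF, 65 °C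
Reagents that add atoms: none
Why: Oxidative addition of the benzylic chloride to zerovalent palladium, base-assisted alkynyl transfer and reductive elimination form the sp–sp3 bond (copper-free Sonogashira-type coupling of a terminal alkyne with a benzyl chloride), and the bulky biarylphosphine suppresses alkyne homocoupling.

Step 3
Reactants: 7 1,3-bis(4-methoxyphenyl)prop-1-yne; 4 3-isopropoxy-4-phenylcyclobut-3-ene-1,2-dione; 8 carbon dioxide
Product: 10 4-(1-hydroxy-2-isopropoxy-4-oxo-3-phenylcyclobut-2-en-1-yl)-2,4-bis(4-methoxyphenyl)buta-2,3-dienoic acid, via allenyl carbinol 9 (not isolated)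
Conditions: 7 (1.1 equiv), n-BuLi (1.05 equiv), THF, −78 °C; 4 (1.0 equiv), −78 °C; LiN(iPr)2 (1.3 equiv), −78 to −60 °C; CO2 (g), −78 °C; cold dilute HCl to pH 3
Reagents that add atoms: none
Why: The propargyl–allenyl lithium from 7 should add 1,2 to the more electrophilic ketone carbonyl of 4 (the one flanked by the isopropoxy carbon, the other being deactivated as a vinylogous ester), lithium diisopropylamide then removes the remaining diaryl-stabilised C–H of the cold lithium alkoxide, and the delocalised anion is carboxylated at its remote terminus because the proximal one sits next to the fully substituted alkoxide carbon (organolithium 1,2-addition followed by carboxylation of an allenyl anion); the carbinol centre and the allene axis form as mixtures that are erased in steps 5 and 6.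

Step 4
Reactants: 10 4-(1-hydroxy-2-isopropoxy-4-oxo-3-phenylcyclobut-2-en-1-yl)-2,4-bis(4-methoxyphenyl)buta-2,3-dienoic acid
Product: 11 methyl 4-(1-hydroxy-2-isopropoxy-4-oxo-3-phenylcyclobut-2-en-1-yl)-2,4-bis(4-methoxyphenyl)buta-2,3-dienoate
Conditions: TMSCHN2 (hexanes), PhMe/MeOH (4:1), 0 °C; AcOH quench
Reagents that add atoms: trimethylsilyldiazomethane, C[Si](C)(C)C=[N+]=[N-] (carbon of the ester methyl group)
Why: Trimethylsilyldiazomethane with methanol O-methylates carboxylic acids at 0 °C under neutral conditions (diazoalkane esterification), the tertiary alcohol and the acid-sensitive hydroxycyclobutenone are untouched, the fully substituted allenoate is too hindered for dipolar cycloaddition at this temperature, and the ester blocks decarboxylation in the later steps.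

Step 5
Reactants: 11 methyl 4-(1-hydroxy-2-isopropoxy-4-oxo-3-phenylcyclobut-2-en-1-yl)-2,4-bis(4-methoxyphenyl)buta-2,3-dienoate
Product: 14 methyl 2-[4-isopropoxy-2-(4-methoxyphenyl)-3,6-dioxo-5-phenylcyclohexa-1,4-dien-1-yl]-2-(4-methoxyphenyl)acetate, via vinylketene 12 (not isolated), via o-quinone methide 13 (not isolated)
Conditions: PhMe (degassed, 0.02 M), 90 °C, dark
Reagents that add atoms: none
Why: Heating opens the cyclobutenone by a conrotatory 4π electrocyclic reaction that breaks the C5–C7a bond and gives vinylketene 12; a 6π electrocyclisation then bonds the electrophilic ketene carbon C7a to the central, sp-hybridised allene carbon C3a to give o-quinone methide 13, and a proton shift from O5 to C3 delivers quinone 14. The closest known reaction type is the thermal ring expansion of 4-allenyl-4-hydroxycyclobutenones to o-quinone methides, the allenyl counterpart of the Moore–Liebeskind squarate benzannulation. The one ring closed is the six-membered carbocycle C3a–C4–C5–C6–C7–C7a, formed by thermal disrotatory 6π closure of the ketene–enol–allene triene. No stereocentre has to be controlled: the carbinol centre and the allene axis are consumed, the geometry of the exocyclic C3a=C3 bond of 13 is lost on tautomerisation, and C3 of 14 is racemic and is flattened again in step 6. The step needs torquoselective outward rotation of the C5 hydroxyl, which its donor character secures and which places the allenyl group cis to the ketene, and it needs closure at C3a, the only allene carbon that can complete a six-membered ring and one that stays unhindered although the allene is tetrasubstituted. Because an allene stands two oxidation levels above an alkene, the ring arrives as a quinone and no oxidant is required.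

Step 6
Reactants: 14 methyl 2-[4-isopropoxy-2-(4-methoxyphenyl)-3,6-dioxo-5-phenylcyclohexa-1,4-dien-1-yl]-2-(4-methoxyphenyl)acetate
Product: 16 peniophorin di-O-methyl ether (5-hydroxy-3,4-bis(4-methoxyphenyl)-7-phenyl-1-benzofuran-2,6-dione), via hydroxyquinone 15 (not isolated)
Conditions: TFA/H2O (9:1), 60 °C
Reagents that add atoms: water, O (oxygen on C6, by addition–elimination at the vinylogous ester)
Why: Hot aqueous acid hydrolyses the vinylogous isopropyl ester to hydroxyquinone 15, whose tautomer carrying the hydroxyl on C7a closes the five-membered lactone onto the methyl ester (5-exo-trig acid-catalysed transesterification), after which enolisation of C3–H toward O5 gives the fully conjugated quinone methide and removes the C3 stereocentre.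

Step 7
Reactants: 16 peniophorin di-O-methyl ether
Product: 17 peniophorin
Conditions: BBr3 (6 equiv), CH2Cl2, −78 °C to rt; H2O
Reagents that add atoms: none
Why: BBr3 complexes each anisole oxygen and bromide removes the methyl group (Lewis-acid cleavage of aryl methyl ethers), while the lactone, the enol and the quinone methide are only complexed and should be released unchanged on aqueous work-up.

Compound list
1 | diisopropyl squarate (3,4-diisopropoxycyclobut-3-ene-1,2-dione) | CC(C)OC1=C(OC(C)C)C(=O)C1=O | starting material
2 | phenyllithium | [Li]c1ccccc1 | starting material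
3 | 4-hydroxy-2,3-diisopropoxy-4-phenylcyclobut-2-en-1-one (racemic, crude, not purified) | CC(C)OC1=C(OC(C)C)C(O)(c2ccccc2)C1=O | intermediate
4 | 3-isopropoxy-4-phenylcyclobut-3-ene-1,2-dione | CC(C)OC1=C(c2ccccc2)C(=O)C1=O | intermediate
5 | 4-ethynylanisole | C#Cc1ccc(OC)cc1 | starting material
6 | 4-methoxybenzyl chloride | ClCc1ccc(OC)cc1 | starting material
7 | 1,3-bis(4-methoxyphenyl)prop-1-yne | COc1ccc(CC#Cc2ccc(OC)cc2)cc1 | intermediate
8 | carbon dioxide | O=C=O | starting material
9 | 4-[1,3-bis(4-methoxyphenyl)propa-1,2-dien-1-yl]-4-hydroxy-3-isopropoxy-2-phenylcyclobut-2-en-1-one (present in the flask as its lithium alkoxide; carbinol centre and allene axis unspecified mixtures) | O=C1C(c2ccccc2)=C(OC(C)C)C1(O)C(=C=Cc1ccc(OC)cc1)c1ccc(OC)cc1 | intermediate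
10 | 4-(1-hydroxy-2-isopropoxy-4-oxo-3-phenylcyclobut-2-en-1-yl)-2,4-bis(4-methoxyphenyl)buta-2,3-dienoic acid (carbinol centre and allene axis unspecified mixtures) | O=C1C(c2ccccc2)=C(OC(C)C)C1(O)C(=C=C(C(=O)O)c1ccc(OC)cc1)c1ccc(OC)cc1 | intermediate
11 | methyl 4-(1-hydroxy-2-isopropoxy-4-oxo-3-phenylcyclobut-2-en-1-yl)-2,4-bis(4-methoxyphenyl)buta-2,3-dienoate (carbinol centre and allene axis unspecified mixtures) | O=C1C(c2ccccc2)=C(OC(C)C)C1(O)C(=C=C(C(=O)OC)c1ccc(OC)cc1)c1ccc(OC)cc1 | intermediate
12 | methyl (5Z)-5-hydroxy-6-isopropoxy-2,4-bis(4-methoxyphenyl)-8-oxo-7-phenylocta-2,3,5,7-tetraenoate (vinylketene; allenyl group cis to the ketene-bearing carbon, allene axis unspecified) | O=C=C(c1ccccc1)/C(OC(C)C)=C(O)\C(=C=C(C(=O)OC)c1ccc(OC)cc1)c1ccc(OC)cc1 | intermediate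
13 | methyl 2-[3-hydroxy-4-isopropoxy-2-(4-methoxyphenyl)-6-oxo-5-phenylcyclohexa-2,4-dien-1-ylidene]-2-(4-methoxyphenyl)acetate (o-quinone methide; exocyclic alkene geometry unspecified) | O=C1C(c2ccccc2)=C(OC(C)C)C(O)=C(c2ccc(OC)cc2)C1=C(C(=O)OC)c1ccc(OC)cc1 | intermediate
14 | methyl 2-[4-isopropoxy-2-(4-methoxyphenyl)-3,6-dioxo-5-phenylcyclohexa-1,4-dien-1-yl]-2-(4-methoxyphenyl)acetate (racemic at C3) | O=C1C(c2ccccc2)=C(OC(C)C)C(=O)C(c2ccc(OC)cc2)=C1C(C(=O)OC)c1ccc(OC)cc1 | intermediate
15 | methyl 2-[4-hydroxy-2-(4-methoxyphenyl)-3,6-dioxo-5-phenylcyclohexa-1,4-dien-1-yl]-2-(4-methoxyphenyl)acetate (racemic at C3) | O=C1C(c2ccccc2)=C(O)C(=O)C(c2ccc(OC)cc2)=C1C(C(=O)OC)c1ccc(OC)cc1 | intermediate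
16 | peniophorin di-O-methyl ether, 5-hydroxy-3,4-bis(4-methoxyphenyl)-7-phenyl-1-benzofuran-2,6-dione (no stereocentre; C3a=C3 fixed in the lactone ring) | O=C1OC2=C(c3ccccc3)C(=O)C(O)=C(c3ccc(OC)cc3)C2=C1c1ccc(OC)cc1 | intermediate
17 | peniophorin, 5-hydroxy-3,4-bis(4-hydroxyphenyl)-7-phenyl-1-benzofuran-2,6-dione (no stereocentre) | O=C1OC2=C(c3ccccc3)C(=O)C(O)=C(c3ccc(O)cc3)C2=C1c1ccc(O)cc1 | target

Total step count: 7. Longest linear sequence: 6 steps (steps 1, 3, 4, 5, 6, 7); step 2 is a one-step side branch.

Steps most likely to fail

1. Step 3. What may go wrong: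
- The second lithiation of the lithium alkoxide may be incomplete, or the alkoxide–carbanion may break down before it is trapped.
- Carboxylation may take place in part at the proximal terminus.
- The soft propargyl anion may add in conjugate fashion to the isopropoxy-bearing carbon of 4 with loss of isopropoxide.

Fallback, setting out from 4 and 7 and returning at 11: the addition is run as before, but the cold lithium alkoxide is silylated in the flask with Me3SiCl and the neutral silyl ether F1 is isolated. F1 is then deprotonated as a simple monoanion with LiN(iPr)2 in THF at −78 °C and acylated directly at the remote terminus with methyl chloroformate, the silyloxy group shielding the proximal carbon further, to give silyl ether ester F2. Bu4NF buffered with AcOH in THF at 0 °C should remove the silyl group and give 11, so that acid 10 and the diazoalkane step are bypassed.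

2. Step 5. What may go wrong:
- Closure of the vinylketene onto the electron-poor, fully substituted allene may be slow, so that the ketene is lost to dimerisation or to adventitious nucleophiles.
- The o-quinone methide may react further before it tautomerises.

Fallback, setting out from 4 and returning at 14: the six-membered ring is built by the alkenyl version of the same squarate benzannulation and the arylacetate arm is attached afterwards. 1-(4-Methoxyphenyl)vinyllithium (from purchased 1-(1-bromovinyl)-4-methoxybenzene and t-BuLi, THF, −78 °C) should add to the same carbonyl of 4 to give alkenyl carbinol F3. Thermolysis in refluxing toluene should give hydroquinone F4, which Ag2O oxidises to trisubstituted quinone F5, whose only unsubstituted ring carbon is C3a. ZnCl2-promoted Mukaiyama–Michael addition of ketene silyl acetal F6 (from methyl (4-methoxyphenyl)acetate, LiN(iPr)2 and Me3SiCl) at that carbon should give, after desilylating work-up, hydroquinone ester F7, and oxidation of F7 with Ag2O gives 14. This route needs an external oxidant twice but relies only on established reactions.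

3. Step 6. What may go wrong:
- Hydrolysis of the methyl ester followed by decarboxylation of the quinonylacetic acid may outrun ring closure.
- Cleavage of the vinylogous isopropyl ester may stall.
- The weakly nucleophilic hydroxyquinone oxygen may close the lactone only slowly.

Fallback, setting out from 14 and returning at 16: the lactone is closed at the hydroquinone oxidation level, where O7a is an ordinary phenol. BCl3 (CH2Cl2, −78 °C) should remove the isopropyl group selectively and give hydroxyquinone 15, isolated in this variant. Zn in AcOH reduces 15 to benzenetriol ester F8, which should lactonise in the warm acetic acid to leuco-lactone F9. Oxidation of F9 with Ag2O (or air) removes the hydrogens on C3 and O6 and gives 16.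

Further compounds
F1 | step 3 | 4-[1,3-bis(4-methoxyphenyl)propa-1,2-dien-1-yl]-3-isopropoxy-2-phenyl-4-(trimethylsilyloxy)cyclobut-2-en-1-one (mixture of isomers) | O=C1C(c2ccccc2)=C(OC(C)C)C1(O[Si](C)(C)C)C(=C=Cc1ccc(OC)cc1)c1ccc(OC)cc1
F2 | step 3 | methyl 4-[2-isopropoxy-4-oxo-3-phenyl-1-(trimethylsilyloxy)cyclobut-2-en-1-yl]-2,4-bis(4-methoxyphenyl)buta-2,3-dienoate (mixture of isomers) | O=C1C(c2ccccc2)=C(OC(C)C)C1(O[Si](C)(C)C)C(=C=C(C(=O)OC)c1ccc(OC)cc1)c1ccc(OC)cc1
F3 | step 5 | 4-hydroxy-3-isopropoxy-4-[1-(4-methoxyphenyl)ethenyl]-2-phenylcyclobut-2-en-1-one (racemic) | O=C1C(c2ccccc2)=C(OC(C)C)C1(O)C(=C)c1ccc(OC)cc1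
F4 | step 5 | 3-isopropoxy-5-(4-methoxyphenyl)-2-phenylbenzene-1,4-diol | COc1ccc(cc1)-c1cc(O)c(-c2ccccc2)c(OC(C)C)c1O
F5 | step 5 | 3-isopropoxy-5-(4-methoxyphenyl)-2-phenylcyclohexa-2,5-diene-1,4-dione | O=C1C=C(c2ccc(OC)cc2)C(=O)C(OC(C)C)=C1c1ccccc1
F6 | step 5 | [1-methoxy-2-(4-methoxyphenyl)ethenyl]oxy(trimethyl)silane (alkene geometry unspecified) | COC(=Cc1ccc(OC)cc1)O[Si](C)(C)C
F7 | step 5 | methyl 2-[2,5-dihydroxy-4-isopropoxy-6-(4-methoxyphenyl)-3-phenylphenyl]-2-(4-methoxyphenyl)acetate (racemic) | COC(=O)C(c1ccc(OC)cc1)c1c(O)c(-c2ccccc2)c(OC(C)C)c(O)c1-c1ccc(OC)cc1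
F8 | step 6 | methyl 2-[2,4,5-trihydroxy-6-(4-methoxyphenyl)-3-phenylphenyl]-2-(4-methoxyphenyl)acetate (racemic) | COC(=O)C(c1ccc(OC)cc1)c1c(O)c(-c2ccccc2)c(O)c(O)c1-c1ccc(OC)cc1
F9 | step 6 | 5,6-dihydroxy-3,4-bis(4-methoxyphenyl)-7-phenyl-1-benzofuran-2(3H)-one (racemic) | O=C1Oc2c(-c3ccccc3)c(O)c(O)c(-c3ccc(OC)cc3)c2C1c1ccc(OC)cc1
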